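**Strategy**

Numbering: pyrazinone N1 (OH), C2 (carbonyl), C3 (methyl), N4, C5 (methoxy), C6; indole positions are primed. Everything rests on opening the indole's pyrrole ring at C3'–C3a' and N1'–C2'. That ring holds the pyrazinylmethyl arm on C3' and borders the prenylated C7', so it splits cleanly into an aniline with bromine and prenyl flanking the amino group and an internal alkyne that already carries the complete O-benzyl pyrazinone. A single palladium heteroannulation unites both halves and forges the five-membered ring; a trimethylsilyl cap on the alkyne dictates which alkyne carbon becomes C2'. Fluoride desilylation and BCl3 debenzylation then deliver the natural product.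

Key step: step 13

Remark: the target has no stereocentre; the alanine-derived centre carried in 8 to 13 is erased in step 8, so any epimerisation on the way is without consequence. Methyl bromoacetate and ethynyltrimethylsilane are taken as further commercial starting materials.

**Route**

Step 1
Reactants: 1 2-bromoaniline; 2 3-chloro-3-methylbut-1-yne
Product: 3 2-bromo-N-(2-methylbut-3-yn-2-yl)aniline
Conditions: CuCl (10 mol %), Et3N, THF, 0 °C to rt
Reagents that add atoms: none
Why: Copper-catalysed propargylic amination of a tertiary propargyl chloride, which proceeds through a copper-bound allenylidene-type electrophile, is the established way to N-(1,1-dimethylpropargyl)anilines and leaves the aryl bromide untouched.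

Step 2
Reactants: 3 2-bromo-N-(2-methylbut-3-yn-2-yl)aniline
Product: 4 2-bromo-N-(2-methylbut-3-en-2-yl)aniline
Conditions: H2 (1 atm), Pd/CaCO3 poisoned with Pb(OAc)2 (Lindlar catalyst), quinoline, EtOAc, rt
Reagents that add atoms: none
Why: Lindlar semihydrogenation stops at the alkene on the lead-poisoned catalyst, which is also too deactivated to cleave the aryl C–Br bond.

Step 3
Reactants: 4 2-bromo-N-(2-methylbut-3-en-2-yl)aniline
Product: 5 2-bromo-6-(3-methylbut-2-en-1-yl)aniline
Conditions: TsOH·H2O (20 mol %), MeCN/H2O (10:1), 70 °C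
Reagents that add atoms: none
Why: Acid-promoted aromatic aza-Claisen rearrangement: N-protonation accelerates the [3,3] shift, which transposes the 1,1-dimethylallyl group into a prenyl group on the only free ortho carbon, and tautomerisation restores the aniline.

Step 4
Reactants: 6 N-Boc-L-alanine; 7 O-benzylhydroxylamine
Product: 8 tert-butyl [(2S)-1-(benzyloxyamino)-1-oxopropan-2-yl]carbamate
Conditions: EDC·HCl, HOBt, CH2Cl2, 0 °C to rt
Reagents that add atoms: none
Why: Carbodiimide/HOBt amide coupling of the acid with the strongly nucleophilic alkoxyamine gives the O-benzyl hydroxamate without touching the existing stereocentre.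

Step 5
Reactants: 8 tert-butyl [(2S)-1-(benzyloxyamino)-1-oxopropan-2-yl]carbamate; 9 methyl bromoacetate
Product: 10 methyl N-(benzyloxy)-N-[N-(tert-butoxycarbonyl)-L-alanyl]glycinate
Conditions: K2CO3, DMF, rt
Reagents that add atoms: none
Why: The hydroxamate N–H is by far the most acidic site, so carbonate generates its anion, which undergoes SN2 N-alkylation with the reactive α-bromo ester.

Step 6
Reactants: 10 methyl N-(benzyloxy)-N-[N-(tert-butoxycarbonyl)-L-alanyl]glycinate
Product: 12 (3S)-1-(benzyloxy)-3-methylpiperazine-2,5-dione, via amine trifluoroacetate salt 11 (not isolated)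
Conditions: TFA, CH2Cl2, rt; evaporate; then Et3N, MeOH, reflux
Reagents that add atoms: none
Why: Acidolytic Boc removal followed, after neutralisation, by 6-exo-trig lactamisation of the free amine onto the methyl ester is the standard diketopiperazine closure, helped here by the tertiary hydroxamate that readily adopts the required cis geometry.

Step 7
Reactants: 12 (3S)-1-(benzyloxy)-3-methylpiperazine-2,5-dione
Product: 13 (3S)-1-(benzyloxy)-5-methoxy-3-methyl-3,6-dihydropyrazin-2(1H)-one
Conditions: Me3OBF4, CH2Cl2, rt; then cold aq. NaHCO3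
Reagents that add atoms: trimethyloxonium tetrafluoroborate, C[O+](C)C.F[B-](F)(F)F
Why: Meerwein O-methylation converts the only secondary lactam into its lactim ether, since the fully substituted hydroxamate cannot form a neutral imidate.

Step 8
Reactants: 13 (3S)-1-(benzyloxy)-5-methoxy-3-methyl-3,6-dihydropyrazin-2(1H)-one
Product: 14 1-(benzyloxy)-5-methoxy-3-methylpyrazin-2(1H)-one
Conditions: DDQ, 1,4-dioxane, rt to 60 °C
Reagents that add atoms: none
Why: DDQ dehydrogenation removes the two para-related hydrogens at C3 and C6 of the dihydropyrazinone, driven by aromatisation, as is routine for dihydropyrazine lactim ethers.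

Step 9
Reactants: 14 1-(benzyloxy)-5-methoxy-3-methylpyrazin-2(1H)-one
Product: 16 1-(benzyloxy)-5-methoxy-3-methyl-2-oxo-1,2-dihydropyrazine-6-carbaldehyde (formyl on C6 in the numbering used here), via iminium chloride 15 (not isolated)
Conditions: POCl3, DMF, 0 °C to rt; then aq. NaOAc
Reagents that add atoms: N,N-dimethylformamide, CN(C)C=O (formyl carbon); water, O (formyl oxygen)
Why: Vilsmeier–Haack formylation: C6 is the only ring C–H and the β-carbon of the C5 enol ether, so the chloroiminium ion attacks there and aqueous hydrolysis of the iminium salt releases the aldehyde.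

Step 10
Reactants: 16 1-(benzyloxy)-5-methoxy-3-methyl-2-oxo-1,2-dihydropyrazine-6-carbaldehyde
Product: 17 1-(benzyloxy)-6-(hydroxymethyl)-5-methoxy-3-methylpyrazin-2(1H)-one
Conditions: NaBH4, MeOH, 0 °C
Reagents that add atoms: none
Why: Borohydride 1,2-reduction of the aldehyde is chemoselective over the amide-type ring carbonyl, the ring C=N bond and the N–O bond at 0 °C.

Step 11
Reactants: 17 1-(benzyloxy)-6-(hydroxymethyl)-5-methoxy-3-methylpyrazin-2(1H)-one
Product: 18 1-(benzyloxy)-6-(bromomethyl)-5-methoxy-3-methylpyrazin-2(1H)-one
Conditions: CBr4, PPh3, CH2Cl2, 0 °C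
Reagents that add atoms: tetrabromomethane, BrC(Br)(Br)Br
Why: Appel bromination activates the primary alcohol as an oxyphosphonium ion that bromide displaces under neutral conditions compatible with the lactim ether and the O-benzyl group.

Step 12
Reactants: 18 1-(benzyloxy)-6-(bromomethyl)-5-methoxy-3-methylpyrazin-2(1H)-one; 19 ethynyltrimethylsilane
Product: 21 1-(benzyloxy)-5-methoxy-3-methyl-6-[3-(trimethylsilyl)prop-2-yn-1-yl]pyrazin-2(1H)-one, via copper acetylide 20 (not isolated)
Conditions: CuI, K2CO3, DMF, rt
Reagents that add atoms: none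
Why: Copper-mediated alkynylation of an activated benzylic-type bromide, as used for skipped diynes: the copper acetylide formed with CuI and carbonate displaces bromide, and the weak heterogeneous base at room temperature limits propargyl-to-allene isomerisation and loss of the silyl group.

Step 13
Reactants: 5 2-bromo-6-(3-methylbut-2-en-1-yl)aniline; 21 1-(benzyloxy)-5-methoxy-3-methyl-6-[3-(trimethylsilyl)prop-2-yn-1-yl]pyrazin-2(1H)-one
Product: 22 1-(benzyloxy)-5-methoxy-3-methyl-6-{[7-(3-methylbut-2-en-1-yl)-2-(trimethylsilyl)-1H-indol-3-yl]methyl}pyrazin-2(1H)-one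
Conditions: Pd[P(t-Bu)3]2 (10 mol %), Cy2NMe, 1,4-dioxane, 80 °C
Reagents that add atoms: none
Why: Zerovalent palladium adds oxidatively to the C–Br bond of 5, the alkyne of 21 inserts syn into the aryl–palladium bond with the aryl carbon bonding to the alkyne carbon that carries the CH2 group, and the amino group then binds divalent palladium before deprotonation by Cy2NMe and C–N reductive elimination complete the cycle. The closest known reaction type is the Larock indole synthesis of ortho-bromoanilines with silyl-capped internal alkynes under bulky trialkylphosphine catalysis. The pyrrole ring is closed as a formal [3+2] heteroannulation: intermolecular carbopalladation makes C3'–C3a', then intramolecular reductive elimination from a six-membered aza-palladacycle makes N1'–C2'. No stereocentre is created. The step needs regioselective insertion, which the bulky trimethylsilyl group secures by ending up next to palladium (hence on C2'), and chemoselectivity, which is secured because the trisubstituted prenyl alkene is meta to the C–Br bond and a poor Heck acceptor and because the weak, hindered amine base should not isomerise the propargylic CH2 to an allene.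

Step 14
Reactants: 22 1-(benzyloxy)-5-methoxy-3-methyl-6-{[7-(3-methylbut-2-en-1-yl)-2-(trimethylsilyl)-1H-indol-3-yl]methyl}pyrazin-2(1H)-one
Product: 23 1-(benzyloxy)-5-methoxy-3-methyl-6-{[7-(3-methylbut-2-en-1-yl)-1H-indol-3-yl]methyl}pyrazin-2(1H)-one
Conditions: Bu4NF, THF, rt to 50 °C
Reagents that add atoms: none
Why: Fluoride-induced protodesilylation of the 2-silylindole: fluoride attacks silicon and the C2' carbanion equivalent is protonated by the water present, while the O-benzyl hydroxamate and the prenyl group are inert to fluoride.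

Step 15
Reactants: 23 1-(benzyloxy)-5-methoxy-3-methyl-6-{[7-(3-methylbut-2-en-1-yl)-1H-indol-3-yl]methyl}pyrazin-2(1H)-one
Product: 24 astepyrazinoxide, 1-hydroxy-5-methoxy-3-methyl-6-{[7-(3-methylbut-2-en-1-yl)-1H-indol-3-yl]methyl}pyrazin-2(1H)-one
Conditions: BCl3, pentamethylbenzene, CH2Cl2, −78 °C; then MeOH, −78 °C to rt
Reagents that add atoms: none
Why: Lewis-acid debenzylation with a non-basic cation scavenger: BCl3 activates the N–O–benzyl oxygen, pentamethylbenzene captures the benzyl cation by Friedel–Crafts alkylation faster than the indole or the alkene can, and at −78 °C neither the prenyl double bond nor the methyl lactim ether should be attacked.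

**Compound list**

1 | 2-bromoaniline | Nc1ccccc1Br | starting material
2 | 3-chloro-3-methylbut-1-yne | CC(C)(Cl)C#C | starting material
3 | 2-bromo-N-(2-methylbut-3-yn-2-yl)aniline | C#CC(C)(C)Nc1ccccc1Br | intermediate
4 | 2-bromo-N-(2-methylbut-3-en-2-yl)aniline | C=CC(C)(C)Nc1ccccc1Br | intermediate
5 | 2-bromo-6-(3-methylbut-2-en-1-yl)aniline | Nc1c(Br)cccc1CC=C(C)C | intermediate
6 | N-Boc-L-alanine, (2S)-2-[(tert-butoxycarbonyl)amino]propanoic acid | C[C@H](NC(=O)OC(C)(C)C)C(=O)O | starting material
7 | O-benzylhydroxylamine | NOCc1ccccc1 | starting material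
8 | tert-butyl [(2S)-1-(benzyloxyamino)-1-oxopropan-2-yl]carbamate | C[C@H](NC(=O)OC(C)(C)C)C(=O)NOCc1ccccc1 | intermediate
9 | methyl bromoacetate | COC(=O)CBr | starting material
10 | methyl N-(benzyloxy)-N-[N-(tert-butoxycarbonyl)-L-alanyl]glycinate | C[C@H](NC(=O)OC(C)(C)C)C(=O)N(OCc1ccccc1)CC(=O)OC | intermediate
11 | methyl N-(L-alanyl)-N-(benzyloxy)glycinate trifluoroacetate salt | C[C@H](N)C(=O)N(OCc1ccccc1)CC(=O)OC.OC(=O)C(F)(F)F | intermediate (not isolated)
12 | (3S)-1-(benzyloxy)-3-methylpiperazine-2,5-dione | C[C@@H]1NC(=O)CN(OCc2ccccc2)C1=O | intermediate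
13 | (3S)-1-(benzyloxy)-5-methoxy-3-methyl-3,6-dihydropyrazin-2(1H)-one | COC1=N[C@@H](C)C(=O)N(OCc2ccccc2)C1 | intermediate
14 | 1-(benzyloxy)-5-methoxy-3-methylpyrazin-2(1H)-one | COc1cn(OCc2ccccc2)c(=O)c(C)n1 | intermediate
15 | N-{[1-(benzyloxy)-5-methoxy-3-methyl-2-oxo-1,2-dihydropyrazin-6-yl]methylidene}-N-methylmethanaminium chloride | COc1nc(C)c(=O)n(OCc2ccccc2)c1C=[N+](C)C.[Cl-] | intermediate (not isolated)
16 | 1-(benzyloxy)-5-methoxy-3-methyl-2-oxo-1,2-dihydropyrazine-6-carbaldehyde | COc1nc(C)c(=O)n(OCc2ccccc2)c1C=O | intermediate
17 | 1-(benzyloxy)-6-(hydroxymethyl)-5-methoxy-3-methylpyrazin-2(1H)-one | COc1nc(C)c(=O)n(OCc2ccccc2)c1CO | intermediate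
18 | 1-(benzyloxy)-6-(bromomethyl)-5-methoxy-3-methylpyrazin-2(1H)-one | COc1nc(C)c(=O)n(OCc2ccccc2)c1CBr | intermediate
19 | ethynyltrimethylsilane | C#C[Si](C)(C)C | starting material
20 | [(trimethylsilyl)ethynyl]copper | C[Si](C)(C)C#C[Cu] | intermediate (not isolated)
21 | 1-(benzyloxy)-5-methoxy-3-methyl-6-[3-(trimethylsilyl)prop-2-yn-1-yl]pyrazin-2(1H)-one | COc1nc(C)c(=O)n(OCc2ccccc2)c1CC#C[Si](C)(C)C | intermediate
22 | 1-(benzyloxy)-5-methoxy-3-methyl-6-{[7-(3-methylbut-2-en-1-yl)-2-(trimethylsilyl)-1H-indol-3-yl]methyl}pyrazin-2(1H)-one | COc1nc(C)c(=O)n(OCc2ccccc2)c1Cc1c([Si](C)(C)C)[nH]c2c(CC=C(C)C)cccc12 | intermediate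
23 | 1-(benzyloxy)-5-methoxy-3-methyl-6-{[7-(3-methylbut-2-en-1-yl)-1H-indol-3-yl]methyl}pyrazin-2(1H)-one | COc1nc(C)c(=O)n(OCc2ccccc2)c1Cc1c[nH]c2c(CC=C(C)C)cccc12 | intermediate
24 | astepyrazinoxide, 1-hydroxy-5-methoxy-3-methyl-6-{[7-(3-methylbut-2-en-1-yl)-1H-indol-3-yl]methyl}pyrazin-2(1H)-one | COc1nc(C)c(=O)n(O)c1Cc1c[nH]c2c(CC=C(C)C)cccc12 | target

**Step count and risk**

Total step count: 15. Longest linear sequence: 12 steps (steps 4 to 15, from 6 to 24).

Steps most likely to fail:

1. Step 13 (key step). Insertion of the hindered silyl alkyne may be too slow, so that the catalyst decays. The amine base may isomerise the propargylic methylene to an allene before insertion. The crowded 2,6-disubstituted aniline may also retard the C–N closure. The fallback sets out from 5, 19 and 18 and comes back at 23. Sonogashira coupling of 5 with 19 (PdCl2(PPh3)2, CuI, Et3N, 70 °C) should give 2-(3-methylbut-2-en-1-yl)-6-[(trimethylsilyl)ethynyl]aniline F1. Bu4NF in refluxing THF should then remove the silyl group and close the ring by 5-endo-dig hydroamination to 7-(3-methylbut-2-en-1-yl)-1H-indole F2. C3'-selective alkylation of this indole with bromide 18 (Zn(OTf)2, i-Pr2NEt, Bu4NI, toluene, rt) should give 23 directly, so step 14 is no longer needed.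

2. Step 12. Carbonate may isomerise the doubly activated propargylic product to the allene. It may also strip the silyl group. The labile bromide may be lost to solvolysis before it couples. The fallback sets out from 18 and comes back at 21. It is a base-free Stille cross-coupling of 18 with tributyl[(trimethylsilyl)ethynyl]stannane (Pd(PPh3)4, toluene, 60 °C), a known benzylic halide–alkynylstannane coupling under neutral conditions. No compound outside the compound list is formed on this path (F0).

3. Step 9. POCl3 may activate the ring carbonyl oxygen instead, with loss of the benzyl group and deoxygenative chlorination. Alternatively C6 may be too weakly nucleophilic for the chloroiminium ion. The fallback sets out from 14 and comes back at 17, bypassing 16 and step 10. Electrophilic bromination with N-bromosuccinimide (MeCN, 0 °C) should give 1-(benzyloxy)-6-bromo-5-methoxy-3-methylpyrazin-2(1H)-one F3. Stille hydroxymethylation with (tributylstannyl)methanol (Pd(PPh3)4, 1,4-dioxane, 90 °C) should then give alcohol 17.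

**Further compounds**

F1 | step 13 | 2-(3-methylbut-2-en-1-yl)-6-[(trimethylsilyl)ethynyl]aniline | Nc1c(CC=C(C)C)cccc1C#C[Si](C)(C)C
F2 | step 13 | 7-(3-methylbut-2-en-1-yl)-1H-indole | CC(C)=CCc1cccc2cc[nH]c12
F0 | step 12 | none | none
F3 | step 9 | 1-(benzyloxy)-6-bromo-5-methoxy-3-methylpyrazin-2(1H)-one | COc1nc(C)c(=O)n(OCc2ccccc2)c1Br
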